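**Plan**

- Target numbering: ring O1, lactone carbonyl C2, acyl-bearing C3, enol carbon C4, stereocentre C5 carrying CH2OH.
- Enabling feature: C2, its carbonyl oxygen and the C4 oxygen together make up one CO2. C2 can therefore sit first on the C4 oxygen, in a 1,3-dioxolan-2-one ring built on O1, C5 and C4, and then shift to the neighbouring C3.
- Retrosynthetic cuts, in order: the trityl O–C bond of a cap on the CH2OH; the ring bond C2–C3, with C2 returned to the C4 oxygen; both C–O bonds of that carbonate, which gives CO2 and a 4-hydroxy ynone (C3≡C4 is the 1,3-diketone at the alkyne level); the acyl–alkyne C–C bond; the alkyne carbon of a four-carbon alkynol made from a glycerate ester.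
- Forward: the iso-C15 Weinreb amide and the chiral-pool alkynol are joined by acetylide acylation. CO2 then builds the transient dioxolanone ring, and its 1,3 O-to-C carboxyl shift closes the furanone ring. Detritylation ends the route.
- Stereochemistry: the single stereocentre C5 (S) comes from methyl (S)-2,2-dimethyl-1,3-dioxolane-4-carboxylate, and no step makes or breaks a bond at it.

Key step: step 6

Remark: the side chain is read as 13-methyltetradecanoyl (iso-C15), and the target is treated as the drawn 4-hydroxy tautomer of the 3-acyl tetronic acid, the tautomers being one compound in solution.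

**Route**

Step 1
Reactants: 1 13-methyltetradecanoic acid
Product: 3 N-methoxy-N,13-dimethyltetradecanamide, via acyl imidazole 2 (not isolated)
Conditions: CDI (1.1 equiv), CH2Cl2, rt; then MeNH(OMe)·HCl (1.3 equiv), rt
Reagents that add atoms: N,O-dimethylhydroxylamine hydrochloride, CNOC.Cl; 1,1'-carbonyldiimidazole, O=C(n1ccnc1)n1ccnc1 (imidazolyl of intermediate 2 only)
Why: Activation of the acid as its acyl imidazole followed by aminolysis is a standard Weinreb amide synthesis, and the amide is the acyl donor that stops at the ketone stage in step 5.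

Step 2
Reactants: 4 methyl (S)-2,2-dimethyl-1,3-dioxolane-4-carboxylate
Product: 6 (R)-4-ethynyl-2,2-dimethyl-1,3-dioxolane, via aldehyde 5 (not isolated)
Conditions: i-Bu2AlH (1.05 equiv), CH2Cl2, −78 °C; then MeOH, K2CO3 (2 equiv), dimethyl (1-diazo-2-oxopropyl)phosphonate (1.3 equiv), −78 °C → rt; product kept as a solution
Reagents that add atoms: dimethyl (1-diazo-2-oxopropyl)phosphonate (Ohira–Bestmann reagent), COP(=O)(OC)C(=[N+]=[N-])C(C)=O
Why: Low-temperature i-Bu2AlH reduction stops at the aluminium hemiacetal, which methanol opens to aldehyde 5 for Seyferth–Gilbert homologation with the Ohira–Bestmann reagent in the same flask; no bond at the stereocentre changes, and the descriptor turns from S to R only because ethynyl ranks below CH2O.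

Step 3
Reactants: 6 (R)-4-ethynyl-2,2-dimethyl-1,3-dioxolane
Product: 7 (R)-but-3-yne-1,2-diol
Conditions: Amberlyst 15 (H+ form), MeOH, rt
Reagents that add atoms: none
Why: Acid-catalysed transketalisation to methanol removes the acetonide without touching the alkyne or the carbinol centre.

Step 4
Reactants: 7 (R)-but-3-yne-1,2-diol
Product: 8 (R)-1-(triphenylmethoxy)but-3-yn-2-ol
Conditions: TrCl (1.05 equiv), Et3N (1.5 equiv), DMAP (5 mol %), CH2Cl2, 0 °C → rt
Reagents that add atoms: trityl chloride, ClC(c1ccccc1)(c1ccccc1)c1ccccc1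
Why: The bulky trityl cation is taken up only by the primary hydroxyl (selective tritylation), which leaves the secondary propargylic hydroxyl as the single site for CO2 capture in step 6.

Step 5
Reactants: 8 (R)-1-(triphenylmethoxy)but-3-yn-2-ol; 3 N-methoxy-N,13-dimethyltetradecanamide
Product: 10 (R)-2-hydroxy-17-methyl-1-(triphenylmethoxy)octadec-3-yn-5-one, via dilithio alkoxide-acetylide 9 (not isolated)
Conditions: n-BuLi (2.1 equiv), THF, −78 → −40 °C; then 3, −78 → −10 °C; inverse quench into cold aq. NH4Cl/HCl buffer (pH ≈ 4)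
Reagents that add atoms: none
Why: Two equivalents of n-BuLi give the alkoxide/acetylide dianion, whose carbon end adds to the Weinreb amide to a chelated tetrahedral intermediate that releases the ynone only on the acidic quench (Weinreb ketone synthesis), so over-addition is avoided and the carbinol stereocentre is untouched.

Step 6
Reactants: 10 (R)-2-hydroxy-17-methyl-1-(triphenylmethoxy)octadec-3-yn-5-one
Product: 13 (S)-4-hydroxy-3-(13-methyltetradecanoyl)-5-[(triphenylmethoxy)methyl]furan-2(5H)-one, via amidinium alkyl carbonate 11 (not isolated), via alkylidene dioxolanone 12 (not isolated)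
Conditions: CO2 (1 atm), DBU (1.5 equiv), DMAP (0.2 equiv), dry MeCN, 0 °C → rt; then cold 0.5 M HCl, EtOAc (brief, two-phase)
Reagents that add atoms: carbon dioxide, O=C=O
Why: Proposed new method: DBU and CO2 turn the only free hydroxyl into alkyl carbonate 11, whose oxygen adds to the electrophilic β-carbon C4 of the ynone (5-exo-dig oxa-Michael closure of the transient dioxolanone ring) to give 12, the cyclic enol carbonate of the 1,3-diketone; DMAP then opens 12 at the carbonate carbon with loss of the diketonate, and C3 of that diketonate attacks the O1-bound acylpyridinium (5-exo-trig, enolexo through the side-chain carbonyl), which forms the C2–C3 bond and closes the furanone ring. The closest known reaction types are the base-mediated carboxylative cyclisation of propargylic alcohols with CO2 to α-alkylidene cyclic carbonates and the DMAP-catalysed Steglich-type 1,3 O-to-C acyl shift of enol esters and enol carbonates of 1,3-dicarbonyl compounds, as used to turn 4-O-acyl tetronates into 3-acyl tetronic acids. No stereocentre is formed: C5 comes from ester 4 and keeps its configuration because no bond to it is made or broken. The step needs CO2 anchored on the C5 oxygen and delivered to C4 and not C3, and it needs C- and not O-acylation; the trityl ether leaves a single hydroxyl, the ynone polarity sends the carbonate oxygen to C4, and only a five-membered ring can then close. C-acylation should win because O-acylation is reversible under DMAP catalysis, whereas the 3-acyl tetronic acid is a strong acid that is removed as its amidinium salt.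

Step 7
Reactants: 13 (S)-4-hydroxy-3-(13-methyltetradecanoyl)-5-[(triphenylmethoxy)methyl]furan-2(5H)-one
Product: 14 (S)-4-hydroxy-5-(hydroxymethyl)-3-(13-methyltetradecanoyl)furan-2(5H)-one (target)
Conditions: TFA, H2O (5 equiv), CH2Cl2, 0 °C → rt
Reagents that add atoms: none
Why: Acid ionises the trityl ether (SN1 acidolysis) and water traps the trityl cation, while the acid-stable 3-acyl tetronic acid and its C5 centre are left unchanged.

**Compound list**

1 | 13-methyltetradecanoic acid | CC(C)CCCCCCCCCCCC(=O)O | starting material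
2 | 1-(1H-imidazol-1-yl)-13-methyltetradecan-1-one (acyl imidazole, formed in the flask) | CC(C)CCCCCCCCCCCC(=O)n1ccnc1 | intermediate
3 | N-methoxy-N,13-dimethyltetradecanamide | CC(C)CCCCCCCCCCCC(=O)N(C)OC | intermediate
4 | methyl (S)-2,2-dimethyl-1,3-dioxolane-4-carboxylate | COC(=O)[C@@H]1COC(C)(C)O1 | starting material
5 | (S)-2,2-dimethyl-1,3-dioxolane-4-carbaldehyde (formed in the flask) | O=C[C@@H]1COC(C)(C)O1 | intermediate
6 | (R)-4-ethynyl-2,2-dimethyl-1,3-dioxolane | C#C[C@@H]1COC(C)(C)O1 | intermediate
7 | (R)-but-3-yne-1,2-diol | C#C[C@H](CO)O | intermediate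
8 | (R)-1-(triphenylmethoxy)but-3-yn-2-ol | C#C[C@H](COC(c1ccccc1)(c1ccccc1)c1ccccc1)O | intermediate
9 | lithium (R)-4-lithio-1-(triphenylmethoxy)but-3-yn-2-olate (dilithio derivative of 8, formed in the flask) | [Li]C#C[C@H](COC(c1ccccc1)(c1ccccc1)c1ccccc1)O[Li] | intermediate
10 | (R)-2-hydroxy-17-methyl-1-(triphenylmethoxy)octadec-3-yn-5-one | CC(C)CCCCCCCCCCCC(=O)C#C[C@H](COC(c1ccccc1)(c1ccccc1)c1ccccc1)O | intermediate
11 | 1,8-diazabicyclo[5.4.0]undec-7-enium (R)-17-methyl-5-oxo-1-(triphenylmethoxy)octadec-3-yn-2-yl carbonate (formed in the flask) | CC(C)CCCCCCCCCCCC(=O)C#C[C@H](COC(c1ccccc1)(c1ccccc1)c1ccccc1)OC(=O)[O-].C1CCC2=[NH+]CCCN2CC1 | intermediate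
12 | (S,Z)-4-(14-methyl-2-oxopentadecylidene)-5-[(triphenylmethoxy)methyl]-1,3-dioxolan-2-one (formed in the flask; Z expected from anti addition) | CC(C)CCCCCCCCCCCC(=O)/C=C1\OC(=O)O[C@H]1COC(c2ccccc2)(c2ccccc2)c2ccccc2 | intermediate
13 | (S)-4-hydroxy-3-(13-methyltetradecanoyl)-5-[(triphenylmethoxy)methyl]furan-2(5H)-one | CC(C)CCCCCCCCCCCC(=O)C1=C(O)[C@H](COC(c2ccccc2)(c2ccccc2)c2ccccc2)OC1=O | intermediate
14 | (S)-4-hydroxy-5-(hydroxymethyl)-3-(13-methyltetradecanoyl)furan-2(5H)-one | CC(C)CCCCCCCCCCCC(=O)C1=C(O)[C@H](CO)OC1=O | target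

**Step count**

Total: 7 steps. Longest linear sequence: 6 steps (4 → 6 → 7 → 8 → 10 → 13 → 14, steps 2 to 7).

**Steps most likely to fail**

1. Step 6 (proposed new method). Base-induced deprotonation at the propargylic carbon of the hydroxy ynone may cause redox isomerisation and erosion of configuration at C5. The amidine or DMAP may add to the ynone, the cascade may stall at the enol carbonate stage, or the alkyl carbonate may lose CO2 again.
   Fallback (known chemistry, Lacey–Dieckmann ring closure): it sets out from 4 and 1 and returns at 13. Acid-catalysed methanolysis of 4 (Amberlyst 15, MeOH) gives methyl (S)-2,3-dihydroxypropanoate F1. Tritylation of its primary hydroxyl (TrCl, Et3N, DMAP) gives methyl (S)-2-hydroxy-3-(triphenylmethoxy)propanoate F2. Acid 1 is condensed with Meldrum's acid (DCC, DMAP, CH2Cl2) to 5-(1-hydroxy-13-methyltetradecylidene)-2,2-dimethyl-1,3-dioxane-4,6-dione F3. Heating F3 with F2 in toluene (acyl ketene trapping) gives methyl (S)-2-[(15-methyl-3-oxohexadecanoyl)oxy]-3-(triphenylmethoxy)propanoate F4. Dieckmann cyclisation of F4 with Bu4NF in THF at rt should give 13, and step 7 follows unchanged.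

2. Step 5. The aggregated alkoxide/acetylide dianion may acylate sluggishly, the liberated N,O-dimethylhydroxylamine may add to the ynone during work-up, and the acidic quench may start to remove the trityl group.
   Fallback: it sets out from 8 and 1 and returns at 10. Silylation of 8 (Et3SiCl, imidazole, CH2Cl2) gives (R)-triethyl{[1-(triphenylmethoxy)but-3-yn-2-yl]oxy}silane F5. Acid 1 with oxalyl chloride (cat. DMF) gives 13-methyltetradecanoyl chloride F6. Palladium/copper-catalysed acylation of the terminal alkyne F5 with F6 (PdCl2(PPh3)2 2 mol %, CuI 4 mol %, Et3N, THF, rt) gives (R)-17-methyl-2-[(triethylsilyl)oxy]-1-(triphenylmethoxy)octadec-3-yn-5-one F7. HF·pyridine buffered with pyridine in THF at 0 °C removes the silyl ether and gives 10.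

3. Step 2. Over-reduction of the ester to the alcohol, epimerisation of the α-alkoxy aldehyde in basic methanol, and loss of the volatile alkyne on concentration are the likely failures.
   Fallback: it sets out from 4 and returns at 6. LiAlH4 reduction of 4 in Et2O gives (R)-(2,2-dimethyl-1,3-dioxolan-4-yl)methanol F8. Swern oxidation gives aldehyde 5, used crude. CBr4/PPh3 (Et3N, CH2Cl2, 0 °C) gives the storable, non-volatile (R)-4-(2,2-dibromoethenyl)-2,2-dimethyl-1,3-dioxolane F9. n-BuLi (2.2 equiv, THF, −78 °C) and then water give 6 (Corey–Fuchs sequence).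

Further compounds
F1 | step 6 | methyl (S)-2,3-dihydroxypropanoate | COC(=O)[C@H](CO)O
F2 | step 6 | methyl (S)-2-hydroxy-3-(triphenylmethoxy)propanoate | COC(=O)[C@H](COC(c1ccccc1)(c1ccccc1)c1ccccc1)O
F3 | step 6 | 5-(1-hydroxy-13-methyltetradecylidene)-2,2-dimethyl-1,3-dioxane-4,6-dione | CC(C)CCCCCCCCCCCC(O)=C1C(=O)OC(C)(C)OC1=O
F4 | step 6 | methyl (S)-2-[(15-methyl-3-oxohexadecanoyl)oxy]-3-(triphenylmethoxy)propanoate | CC(C)CCCCCCCCCCCC(=O)CC(=O)O[C@@H](COC(c1ccccc1)(c1ccccc1)c1ccccc1)C(=O)OC
F5 | step 5 | (R)-triethyl{[1-(triphenylmethoxy)but-3-yn-2-yl]oxy}silane | C#C[C@H](COC(c1ccccc1)(c1ccccc1)c1ccccc1)O[Si](CC)(CC)CC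
F6 | step 5 | 13-methyltetradecanoyl chloride | CC(C)CCCCCCCCCCCC(=O)Cl
F7 | step 5 | (R)-17-methyl-2-[(triethylsilyl)oxy]-1-(triphenylmethoxy)octadec-3-yn-5-one | CC(C)CCCCCCCCCCCC(=O)C#C[C@H](COC(c1ccccc1)(c1ccccc1)c1ccccc1)O[Si](CC)(CC)CC
F8 | step 2 | (R)-(2,2-dimethyl-1,3-dioxolan-4-yl)methanol | OC[C@@H]1COC(C)(C)O1
F9 | step 2 | (R)-4-(2,2-dibromoethenyl)-2,2-dimethyl-1,3-dioxolane | BrC(Br)=C[C@@H]1COC(C)(C)O1
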